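**Strategy.** The plan rests on the C3–C4 bond of ring C of the 5,7-dihydroxyflavanone (unit 1), read as an umpoled acylation: the target holds a 1,4-diketone, C4(=O)–C3–C3''–C4''(=O), across the interflavanone bond. An aroyl radical at C4, made from a phenyl selenoester, closes this ring 6-exo onto C3 of the exocyclic enone C3=C3''–C4''=O of a preformed 3-alkylidene flavanone (unit 2). The same step sets C3 (trans to the C2 aryl) and, by hydrogen transfer anti to the C2'' aryl, the cis C3'' centre. The precursor is a salicylic selenoester aryl ether; both aryl carbinol centres come from one C2-symmetric (R,R)-butynediol.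

Key step: step 13

Remark: flavanone numbering is used throughout. Unprimed locants (C2, C3, C4, ring C) belong to the 5,7-dihydroxy unit (unit 1) and double-primed locants to the 7-methoxy unit (unit 2), also for the atoms that will become these positions. 2-Fluoro-4,6-dimethoxybenzaldehyde is taken as a purchasable compound.

**Step 1**
Reactants: 1 4-methoxybenzaldehyde (2 equiv); 2 acetylene
Product: 4 1,4-bis(4-methoxyphenyl)but-2-yne-1,4-diol (racemic and meso forms), via acetylenebis(magnesium bromide) 3 (not isolated)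
Conditions: 2 (gas), EtMgBr (2.1 equiv), THF, 45 °C; then 1 (2 equiv), 0 °C to rt; H2O work-up
Reagents that add atoms: 4-methoxybenzaldehyde (second equivalent), COc1ccc(C=O)cc1
Why: Double deprotonation of acetylene gives the bis-Grignard reagent, whose two acetylide carbons each add to one molecule of the aldehyde (1,2-addition), and the configuration of the carbinols is irrelevant because both are oxidised in step 2.

**Step 2**
Reactants: 4 1,4-bis(4-methoxyphenyl)but-2-yne-1,4-diol
Product: 5 1,4-bis(4-methoxyphenyl)but-2-yne-1,4-dione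
Conditions: activated MnO2 (excess), CH2Cl2, rt
Reagents that add atoms: none
Why: MnO2 oxidises benzylic-propargylic alcohols selectively to the conjugated ynedione without touching the aryl ethers or the triple bond.

**Step 3**
Reactants: 5 1,4-bis(4-methoxyphenyl)but-2-yne-1,4-dione
Product: 6 (1R,4R)-1,4-bis(4-methoxyphenyl)but-2-yne-1,4-diol
Conditions: (R)-Alpine-Borane (3 equiv), THF, 0 °C to rt; H2O work-up; recrystallisation
Reagents that add atoms: none
Why: Midland reduction: the β-hydride is transferred through a boat-like six-membered transition state in which the slim alkynyl arm sits next to the pinane methyl and the aryl group points away, so each ketone should give the (R)-carbinol, and the double reduction channels the minor stereo-error into the meso diol, which is removed by crystallisation.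

**Step 4**
Reactants: 7 2-fluoro-4,6-dimethoxybenzaldehyde
Product: 8 2-fluoro-4,6-dihydroxybenzaldehyde
Conditions: BBr3 (3 equiv), CH2Cl2, −78 °C to rt; H2O work-up
Reagents that add atoms: none
Why: Lewis acid demethylation: bromide attacks the O-methyl group of each boron-complexed ether, and the aldehyde and the aryl fluoride are recovered on aqueous work-up.

**Step 5**
Reactants: 8 2-fluoro-4,6-dihydroxybenzaldehyde
Product: 9 2,4-bis(benzyloxy)-6-fluorobenzaldehyde
Conditions: BnBr (2.2 equiv), K2CO3, DMF, rt to 50 °C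
Reagents that add atoms: benzyl bromide, BrCc1ccccc1
Why: Williamson ether synthesis masks the future 5- and 7-hydroxyls with groups that leave by neutral hydrogenolysis at the end.

**Step 6**
Reactants: 6 (1R,4R)-1,4-bis(4-methoxyphenyl)but-2-yne-1,4-diol; 9 2,4-bis(benzyloxy)-6-fluorobenzaldehyde
Product: 10 2,4-bis(benzyloxy)-6-{[(1R,4R)-4-hydroxy-1,4-bis(4-methoxyphenyl)but-2-yn-1-yl]oxy}benzaldehyde
Conditions: 6 (2 equiv, excess recovered), NaH (1 equiv), DMF, 0 °C to rt
Reagents that add atoms: none
Why: Nucleophilic aromatic substitution (addition-elimination) of the fluoride ortho to the formyl group by one alkoxide of the diol leaves the carbinol C–O bond intact, so the (R) centre is kept, and because the two hydroxyls are homotopic, mono-arylation gives a single compound.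

**Step 7**
Reactants: 10 the mono-ether aldehyde
Product: 11 2,4-bis(benzyloxy)-6-{[(1R,4R)-4-hydroxy-1,4-bis(4-methoxyphenyl)but-2-yn-1-yl]oxy}benzoic acid
Conditions: NaClO2, NaH2PO4, 2-methyl-2-butene, t-BuOH/THF/H2O, rt
Reagents that add atoms: sodium chlorite, [Na+].[O-]Cl=O
Why: Pinnick oxidation under buffered conditions with a hypochlorite scavenger takes this arene out of the carbene chemistry of step 11 and prepares the later acyl radical precursor, while alkyne, carbinol and ethers are inert.

**Step 8**
Reactants: 7 2-fluoro-4,6-dimethoxybenzaldehyde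
Product: 12 2-fluoro-6-hydroxy-4-methoxybenzaldehyde
Conditions: BCl3 (1.1 equiv), CH2Cl2, −78 to 0 °C; H2O work-up
Reagents that add atoms: none
Why: Chelation-controlled demethylation: only the methoxy group ortho to the formyl group can form a six-membered boron chelate with the carbonyl oxygen, so the 4-methoxy group (the future 7''-OMe) stays.

**Step 9**
Reactants: 12 2-fluoro-6-hydroxy-4-methoxybenzaldehyde
Product: 13 2-(benzyloxy)-6-fluoro-4-methoxybenzaldehyde
Conditions: BnBr (1.1 equiv), K2CO3, DMF, 50 °C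
Reagents that add atoms: benzyl bromide, BrCc1ccccc1
Why: Williamson ether synthesis of the chelated phenol masks the future 5''-hydroxyl as a benzyl ether.

**Step 10**
Reactants: 11 the mono-ether acid; 13 2-(benzyloxy)-6-fluoro-4-methoxybenzaldehyde
Product: 14 2,4-bis(benzyloxy)-6-{[(1R,4R)-4-[3-(benzyloxy)-2-formyl-5-methoxyphenoxy]-1,4-bis(4-methoxyphenyl)but-2-yn-1-yl]oxy}benzoic acid
Conditions: NaH (2.2 equiv), DMF, 0 °C to rt; then aq. NaHSO4
Reagents that add atoms: none
Why: Second nucleophilic aromatic substitution: the dianion of 11 attacks the fluoroarene through the alkoxide only, the hindered carboxylate being unreactive, with retention at the carbinol carbon.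

**Step 11**
Reactants: 14 the bis-ether acid aldehyde
Product: 15 2,4-bis(benzyloxy)-6-{(1S)-2-[(2R)-5-(benzyloxy)-7-methoxy-2-(4-methoxyphenyl)-4-oxochroman-3-ylidene]-1-(4-methoxyphenyl)ethoxy}benzoic acid, E alkene (the CH(OAr)(anisyl) carbon trans to C4''=O)
Conditions: 3-mesityl-5,6,7,8-tetrahydro-4H-cyclohepta[d]thiazol-3-ium perchlorate (20 mol%), K2CO3 (1.3 equiv), THF, 70 °C; then aq. KHSO4
Reagents that add atoms: none
Why: Carbene-catalysed intramolecular hydroacylation of an unactivated alkyne: the Breslow intermediate of the aldehyde adds across the triple bond in a concerted, Conia-ene-like syn fashion (6-exo-dig), which closes the pyranone of unit 2 and gives the E exocyclic enone, while the potassium carboxylate on the other arene is a spectator and C2 and C2'' keep their spatial arrangement (the descriptors change only through the priority rules).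

**Step 12**
Reactants: 15 the enone acid
Product: 16 Se-phenyl 2,4-bis(benzyloxy)-6-{(1S)-2-[(2R)-5-(benzyloxy)-7-methoxy-2-(4-methoxyphenyl)-4-oxochroman-3-ylidene]-1-(4-methoxyphenyl)ethoxy}benzenecarboselenoate, E alkene
Conditions: PhSeSePh (1.5 equiv), Bu3P (1.5 equiv), CH2Cl2, 0 °C to rt
Reagents that add atoms: diphenyl diselenide, c1ccc(cc1)[Se][Se]c1ccccc1
Why: Redox condensation: the acid is activated as an acyloxyphosphonium ion and captured by phenylselenolate, giving the acyl radical precursor under neutral conditions.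

**Step 13**
Reactants: 16 the phenyl selenoester
Product: 17 (2S,3R)-5,7-bis(benzyloxy)-3-[(2S,3S)-5-(benzyloxy)-7-methoxy-2-(4-methoxyphenyl)-4-oxochroman-3-yl]-2-(4-methoxyphenyl)chroman-4-one
Conditions: Bu3SnH (1.5 equiv) and AIBN (0.2 equiv) added by syringe pump, benzene (0.005 M), 80 °C
Reagents that add atoms: none
Why: Bu3Sn• abstracts PhSe from 16 to give the aroyl radical at C4, a nucleophilic σ-radical that adds to the electrophilic enone β-carbon C3 and so joins two acceptor carbons by polarity reversal; the resulting α-keto radical at C3'' is reduced by Bu3SnH, which carries the chain. The closest known reaction type is the acyl radical (phenyl selenoester/Bu3SnH) cyclisation onto Michael acceptors, a radical counterpart of the Stetter reaction. Ring C of unit 1 closes in the 6-exo-trig mode. C3 is controlled by C2: in the chair-like transition state C2–H eclipses the alkene (allylic 1,3-strain) and the anisyl group is pseudo-equatorial, so the C3–C3'' bond should end up trans to it (3R), whatever the alkene geometry. C3'' is controlled by C2'': allylic 1,2-strain turns the C2'' anisyl group pseudo-axial in the planar radical and Bu3SnH should deliver hydrogen to the opposite face, giving the cis-2'',3'' unit (3''S); a carbene-catalysed Stetter closure was not chosen because its internal syn proton transfer is expected to give the trans unit on this E enone. The step needs ring closure to outrun reduction of the aroyl radical (activated acceptor, high dilution, slow stannane addition) and 6-exo to beat 7-endo attack (enone polarisation).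

**Step 14**
Reactants: 17 the tribenzyl biflavanone
Product: 18 (2S,3R)-5,7-dihydroxy-3-[(2S,3S)-5-hydroxy-7-methoxy-2-(4-methoxyphenyl)-4-oxochroman-3-yl]-2-(4-methoxyphenyl)chroman-4-one (CNP0184936.3)
Conditions: H2 (1 atm), 10% Pd/C, EtOAc/THF, rt
Reagents that add atoms: none
Why: Hydrogenolysis of the three benzyl aryl ethers under neutral conditions frees the 5-, 7- and 5''-hydroxyls without enolisation, so the kinetically set cis C3'' centre and C3 are not epimerised, and the methyl ethers and both ketones survive at 1 atm.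

**Compound list**
1 | 4-methoxybenzaldehyde | COc1ccc(C=O)cc1 | starting material
2 | acetylene | C#C | starting material
3 | acetylenebis(magnesium bromide) | Br[Mg]C#C[Mg]Br | intermediate (not isolated)
4 | 1,4-bis(4-methoxyphenyl)but-2-yne-1,4-diol (racemic and meso) | COc1ccc(cc1)C(O)C#CC(O)c1ccc(OC)cc1 | intermediate
5 | 1,4-bis(4-methoxyphenyl)but-2-yne-1,4-dione | COc1ccc(cc1)C(=O)C#CC(=O)c1ccc(OC)cc1 | intermediate
6 | (1R,4R)-1,4-bis(4-methoxyphenyl)but-2-yne-1,4-diol | COc1ccc(cc1)[C@@H](O)C#C[C@H](O)c1ccc(OC)cc1 | intermediate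
7 | 2-fluoro-4,6-dimethoxybenzaldehyde | COc1cc(F)c(C=O)c(OC)c1 | starting material
8 | 2-fluoro-4,6-dihydroxybenzaldehyde | Oc1cc(F)c(C=O)c(O)c1 | intermediate
9 | 2,4-bis(benzyloxy)-6-fluorobenzaldehyde | O=Cc1c(F)cc(OCc2ccccc2)cc1OCc1ccccc1 | intermediate
10 | 2,4-bis(benzyloxy)-6-{[(1R,4R)-4-hydroxy-1,4-bis(4-methoxyphenyl)but-2-yn-1-yl]oxy}benzaldehyde | COc1ccc(cc1)[C@@H](Oc1cc(OCc2ccccc2)cc(OCc2ccccc2)c1C=O)C#C[C@H](O)c1ccc(OC)cc1 | intermediate
11 | 2,4-bis(benzyloxy)-6-{[(1R,4R)-4-hydroxy-1,4-bis(4-methoxyphenyl)but-2-yn-1-yl]oxy}benzoic acid | COc1ccc(cc1)[C@@H](Oc1cc(OCc2ccccc2)cc(OCc2ccccc2)c1C(=O)O)C#C[C@H](O)c1ccc(OC)cc1 | intermediate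
12 | 2-fluoro-6-hydroxy-4-methoxybenzaldehyde | COc1cc(O)c(C=O)c(F)c1 | intermediate
13 | 2-(benzyloxy)-6-fluoro-4-methoxybenzaldehyde | COc1cc(F)c(C=O)c(OCc2ccccc2)c1 | intermediate
14 | 2,4-bis(benzyloxy)-6-{[(1R,4R)-4-[3-(benzyloxy)-2-formyl-5-methoxyphenoxy]-1,4-bis(4-methoxyphenyl)but-2-yn-1-yl]oxy}benzoic acid | COc1ccc(cc1)[C@@H](Oc1cc(OCc2ccccc2)cc(OCc2ccccc2)c1C(=O)O)C#C[C@H](Oc1cc(OC)cc(OCc2ccccc2)c1C=O)c1ccc(OC)cc1 | intermediate
15 | 2,4-bis(benzyloxy)-6-{(1S)-2-[(2R)-5-(benzyloxy)-7-methoxy-2-(4-methoxyphenyl)-4-oxochroman-3-ylidene]-1-(4-methoxyphenyl)ethoxy}benzoic acid (E) | O=C1c2c(OCc3ccccc3)cc(OC)cc2O[C@H](c2ccc(OC)cc2)/C1=C\[C@@H](c1ccc(OC)cc1)Oc1cc(OCc2ccccc2)cc(OCc2ccccc2)c1C(=O)O | intermediate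
16 | Se-phenyl selenoester of 15 (E) | O=C1c2c(OCc3ccccc3)cc(OC)cc2O[C@H](c2ccc(OC)cc2)/C1=C\[C@@H](c1ccc(OC)cc1)Oc1cc(OCc2ccccc2)cc(OCc2ccccc2)c1C(=O)[Se]c1ccccc1 | intermediate
17 | (2S,3R)-5,7-bis(benzyloxy)-3-[(2S,3S)-5-(benzyloxy)-7-methoxy-2-(4-methoxyphenyl)-4-oxochroman-3-yl]-2-(4-methoxyphenyl)chroman-4-one | COc1ccc([C@H]2Oc3cc(OCc4ccccc4)cc(OCc4ccccc4)c3C(=O)[C@@H]2[C@@H]2C(=O)c3c(OCc4ccccc4)cc(OC)cc3O[C@@H]2c2ccc(OC)cc2)cc1 | intermediate
18 | (2S,3R)-5,7-dihydroxy-3-[(2S,3S)-5-hydroxy-7-methoxy-2-(4-methoxyphenyl)-4-oxochroman-3-yl]-2-(4-methoxyphenyl)chroman-4-one | COc1ccc([C@H]2Oc3cc(O)cc(O)c3C(=O)[C@@H]2[C@@H]2C(=O)c3c(O)cc(OC)cc3O[C@@H]2c2ccc(OC)cc2)cc1 | target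

**Step count.** Total: 14 steps. Longest linear sequence: 10 steps (1, 2, 3, 6, 7, 10, 11, 12, 13, 14).

**Steps most likely to fail**

1. Step 13. What may go wrong:
   - hydrogen transfer to the aroyl radical before ring closure, since in the E enone the face of C3 that the tether reaches lies syn to the pseudo-axial C2'' aryl group;
   - intramolecular hydrogen shifts to the aroyl radical from C2–H or a benzylic OCH2;
   - hydrogen delivery to the wrong face of the C3'' radical.

   Fallback (sets out from 15, returns at 17): a radical-polar crossover replaces the stannane chain. Acid 15, PPh3 and [Ir(dF(CF3)ppy)2(dtbbpy)]PF6 under blue light (2,4,6-collidine, MeCN/H2O) should give the same aroyl radical by deoxygenation of the acid. After 6-exo closure the C3'' radical is reduced to the enolate, which the bulky collidinium ion should protonate anti to the C2'' aryl group. New compounds: none F0.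

2. Step 11. What may go wrong:
   - base-induced loss of the allylic C2''–H and migration of the exocyclic double bond into the ring, which would erase C2'';
   - slow carbene addition at the doubly ortho-substituted aldehyde in the presence of the carboxylate.

   Fallback (sets out from 6, returns at 15): the two substitutions are run in the reverse order and the unit 2 pyranone is closed by a neutral acyl radical cyclisation. Diol 6 is first arylated with 13 (NaH, DMF) to give 2-(benzyloxy)-6-{[(1R,4R)-4-hydroxy-1,4-bis(4-methoxyphenyl)but-2-yn-1-yl]oxy}-4-methoxybenzaldehyde F1. Pinnick oxidation gives 2-(benzyloxy)-6-{[(1R,4R)-4-hydroxy-1,4-bis(4-methoxyphenyl)but-2-yn-1-yl]oxy}-4-methoxybenzoic acid F2. Arylation with 9 gives 2-(benzyloxy)-6-{[(1R,4R)-4-[3,5-bis(benzyloxy)-2-formylphenoxy]-1,4-bis(4-methoxyphenyl)but-2-yn-1-yl]oxy}-4-methoxybenzoic acid F3, with the acid on the unit 2 arene and the aldehyde on the unit 1 arene. PhSeSePh/Bu3P gives the Se-phenyl selenoester of F3 F4. Bu3SnH/AIBN (benzene, 80 °C) should close the unit 2 ring by 6-exo-dig aroyl radical addition to the alkyne and give 2,4-bis(benzyloxy)-6-{(1S)-2-[(2R)-5-(benzyloxy)-7-methoxy-2-(4-methoxyphenyl)-4-oxochroman-3-ylidene]-1-(4-methoxyphenyl)ethoxy}benzaldehyde (E/Z mixture) F5. Pinnick oxidation then returns to 15, as an E/Z mixture whose isomers are both expected to converge in step 13.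

3. Step 3. What may go wrong:
   - incomplete facial discrimination between the aryl and alkynyl groups of the ynedione;
   - conjugate hydride addition or hydroboration at the electron-poor triple bond.

   Fallback (sets out from 1, returns at 6): catalytic asymmetric alkynylation replaces the reduction. Me2Zn/ProPhenol-catalysed addition of (trimethylsilyl)acetylene to 1, with the ligand enantiomer chosen for the R carbinol, gives (R)-1-(4-methoxyphenyl)-3-(trimethylsilyl)prop-2-yn-1-ol F6. K2CO3/MeOH gives (S)-1-(4-methoxyphenyl)prop-2-yn-1-ol F7; the spatial arrangement is unchanged, and the descriptor changes only because the terminal ethynyl group ranks below the aryl group. A second Me2Zn/ProPhenol alkynylation of 1 with F7, using the same ligand enantiomer, gives 6.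

**Further compounds**
F0 | step 13 | none | none
F1 | step 11 | 2-(benzyloxy)-6-{[(1R,4R)-4-hydroxy-1,4-bis(4-methoxyphenyl)but-2-yn-1-yl]oxy}-4-methoxybenzaldehyde | COc1ccc(cc1)[C@@H](O)C#C[C@H](Oc1cc(OC)cc(OCc2ccccc2)c1C=O)c1ccc(OC)cc1
F2 | step 11 | 2-(benzyloxy)-6-{[(1R,4R)-4-hydroxy-1,4-bis(4-methoxyphenyl)but-2-yn-1-yl]oxy}-4-methoxybenzoic acid | COc1ccc(cc1)[C@@H](O)C#C[C@H](Oc1cc(OC)cc(OCc2ccccc2)c1C(=O)O)c1ccc(OC)cc1
F3 | step 11 | 2-(benzyloxy)-6-{[(1R,4R)-4-[3,5-bis(benzyloxy)-2-formylphenoxy]-1,4-bis(4-methoxyphenyl)but-2-yn-1-yl]oxy}-4-methoxybenzoic acid | COc1ccc(cc1)[C@@H](Oc1cc(OCc2ccccc2)cc(OCc2ccccc2)c1C=O)C#C[C@H](Oc1cc(OC)cc(OCc2ccccc2)c1C(=O)O)c1ccc(OC)cc1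
F4 | step 11 | Se-phenyl selenoester of F3 | COc1ccc(cc1)[C@@H](Oc1cc(OCc2ccccc2)cc(OCc2ccccc2)c1C=O)C#C[C@H](Oc1cc(OC)cc(OCc2ccccc2)c1C(=O)[Se]c1ccccc1)c1ccc(OC)cc1
F5 | step 11 | 2,4-bis(benzyloxy)-6-{(1S)-2-[(2R)-5-(benzyloxy)-7-methoxy-2-(4-methoxyphenyl)-4-oxochroman-3-ylidene]-1-(4-methoxyphenyl)ethoxy}benzaldehyde (E/Z mixture) | O=C1c2c(OCc3ccccc3)cc(OC)cc2O[C@H](c2ccc(OC)cc2)C1=C[C@@H](c1ccc(OC)cc1)Oc1cc(OCc2ccccc2)cc(OCc2ccccc2)c1C=O
F6 | step 3 | (R)-1-(4-methoxyphenyl)-3-(trimethylsilyl)prop-2-yn-1-ol | COc1ccc(cc1)[C@@H](O)C#C[Si](C)(C)C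
F7 | step 3 | (S)-1-(4-methoxyphenyl)prop-2-yn-1-ol | COc1ccc(cc1)[C@@H](O)C#C
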